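**Plan** (prostanoid numbering; ring = C8 alkylidene carbon, C9 ketone, C10 C–Cl, C11 =CH, C12 C–OAc)

- Retrosynthetic cuts, in order: the acetyl–O bond at C12; C7=C8 (aldol condensation with a C1–C7 enal); then C10 with its chlorine is excised from the ring (bonds C9–C10 and C10–C11), contracting the cyclopentenone to a cyclobutanone; last C12–C13.
- Enabling feature: the C9(=O)–C10(Cl)=C11H triad is what a dichlorocarbene leaves after adding to the C9=C11 enol double bond of a four-membered ketone and opening the housane formed. Without C10 the ring C8–C9–C11–C12 is an achiral 3,3-disubstituted cyclobutanone with a mirror plane through C9 and C12.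
- Forward: the C13–C20 chain is joined to a cyclobutanone (C12–C13); the four-membered ring is desymmetrised as its enol silane; the five-membered chloroenone ring arises from it by one-carbon ring expansion; the C1–C7 chain is then joined at C8 and the acetate is put on last.
- Stereochemistry: C12 comes from enantiotopic-group-selective deprotonation by a chiral lithium amide, since the side of C12 on which C10 is inserted decides its configuration. 14Z comes from (Z)-oct-2-en-1-ol and is kept by α-selective allylbarium addition; 5Z from a (Z)-selective Wittig reaction; 7E from E1cB dehydration of the aldol.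

Key step: step 7

Assumption (remark on the chemistry): the (R,R)-enantiomer of lithium bis(1-phenylethyl)amide is taken to remove the α-proton that leads to the (S)-enol silane 10. The sense of induction on this 3,3-disubstituted cyclobutanone would have to be confirmed, and the (S,S)-amide would be used if it proved opposite.

**Route**

Step 1
Reactants: 1 (Z)-oct-2-en-1-ol
Product: 2 (Z)-1-chlorooct-2-ene
Conditions: PPh3, hexachloroacetone, CH2Cl2, 0 °C
Reagents that add atoms: hexachloroacetone, O=C(C(Cl)(Cl)Cl)C(Cl)(Cl)Cl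
Why: Appel-type chlorination converts the primary allylic alcohol into the chloride by SN2 displacement of the alkoxyphosphonium ion, so neither allylic transposition nor loss of the (Z) geometry is expected.

Step 2
Reactants: 2 (Z)-1-chlorooct-2-ene; 3 3-(benzyloxy)cyclobutan-1-one
Product: 5 3-(benzyloxy)-1-[(Z)-oct-2-en-1-yl]cyclobutan-1-ol (cis/trans mixture), via (Z)-oct-2-enylbarium chloride 4 (not isolated)
Conditions: BaI2, lithium biphenylide (2 equiv), THF, 20 °C; 2, −78 °C; 3, −78 °C; then aq NH4Cl
Reagents that add atoms: none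
Why: Allylbarium reagents made and kept at −78 °C add to ketones at the α-carbon with retention of olefin geometry (α-selective carbonyl allylation), which forms C12–C13 and the tertiary carbinol without transposition; the cis/trans relation to the benzyloxy group is irrelevant because that carbon becomes the carbonyl carbon C9 in step 5.

Step 3
Reactants: 5 3-(benzyloxy)-1-[(Z)-oct-2-en-1-yl]cyclobutan-1-ol
Product: 6 {[3-(benzyloxy)-1-((Z)-oct-2-en-1-yl)cyclobutyl]oxy}triethylsilane
Conditions: Et3SiOTf, 2,6-lutidine, CH2Cl2, −78 → 0 °C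
Reagents that add atoms: triethylsilyl trifluoromethanesulfonate, CC[Si](CC)(CC)OS(=O)(=O)C(F)(F)F
Why: Silylation of the hindered tertiary alcohol with the silyl triflate (standard silyl ether protection) masks the later β-hydroxy ketone against retro-aldol ring opening.

Step 4
Reactants: 6 {[3-(benzyloxy)-1-((Z)-oct-2-en-1-yl)cyclobutyl]oxy}triethylsilane
Product: 7 3-[(Z)-oct-2-en-1-yl]-3-(triethylsilyloxy)cyclobutan-1-ol
Conditions: lithium 4,4'-di-tert-butylbiphenylide, THF, −78 °C; then H2O
Reagents that add atoms: none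
Why: Reductive cleavage of the benzyl ether by electron transfer from the arene radical anion (dissolving-metal-type debenzylation) leaves the isolated (Z)-alkene and the silyl ether untouched, which hydrogenolysis would not.

Step 5
Reactants: 7 3-[(Z)-oct-2-en-1-yl]-3-(triethylsilyloxy)cyclobutan-1-ol
Product: 8 3-[(Z)-oct-2-en-1-yl]-3-(triethylsilyloxy)cyclobutan-1-one
Conditions: Dess–Martin periodinane, NaHCO3, CH2Cl2, 0 → 20 °C
Reagents that add atoms: none
Why: Dess–Martin oxidation under buffered, non-basic conditions should give the cyclobutanone without β-elimination of the silyloxy group; the product is achiral.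

Step 6
Reactants: 8 3-[(Z)-oct-2-en-1-yl]-3-(triethylsilyloxy)cyclobutan-1-one
Product: 10 (S)-1,3-bis(triethylsilyloxy)-3-[(Z)-oct-2-en-1-yl]cyclobut-1-ene, via lithium cyclobutenolate 9 (not isolated)
Conditions: (R,R)-bis(1-phenylethyl)amine, n-BuLi, THF, −78 °C; Et3SiCl, then 8, −100 °C; non-aqueous work-up, product kept cold and used at once
Reagents that add atoms: chlorotriethylsilane, CC[Si](Cl)(CC)CC
Why: Enantiotopic-group-selective deprotonation of the prochiral cyclobutanone by a C2-symmetric chiral lithium amide with internal silyl chloride quench (asymmetric deprotonation, desymmetrisation) fixes on which α-carbon the enol double bond lies and thereby defines the configuration of C12, the only stereocentre of the ring.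

Step 7
Reactants: 10 (S)-1,3-bis(triethylsilyloxy)-3-[(Z)-oct-2-en-1-yl]cyclobut-1-ene
Product: 12 (S)-2-chloro-4-[(Z)-oct-2-en-1-yl]-4-(triethylsilyloxy)cyclopent-2-en-1-one, via dichlorobis(silyloxy)bicyclo[2.1.0]pentane 11 (not isolated)
Conditions: CHCl3, KOt-Bu, pentane, −40 → 0 °C
Reagents that add atoms: chloroform, ClC(Cl)Cl
Why: Proposed new method: dichlorocarbene (from CHCl3 and KOt-Bu) adds in a concerted [2+1] cycloaddition to the electron-rich C9=C11 enol double bond of 10 to give the housane 11, in which the silyloxy oxygen assists loss of the endo chloride with disrotatory cleavage of the central C9–C11 bond (cyclopropyl-to-allyl cation opening), and the 2-chloro-1-silyloxyallyl cation then loses Et3SiCl to give the enone. The closest known reaction type is the dichlorocarbene ring enlargement of silyl enol ethers of five- to seven-membered ketones to 2-chloro-2-enones, together with the ready rearrangement of dihalocarbene adducts of cyclobutenes to 2,3-dihalocyclopentenes; it is extended here to a 1-silyloxycyclobut-1-ene, where relief of housane strain should make the opening faster still. The only ring closed is the transient cyclopropane (carbene addition to an alkene), and the five-membered ring arises when the bond shared by the three- and four-membered rings breaks, so that the carbene carbon enters as C10 with its chlorine between C9 and C11. The two ring-fusion stereocentres of 11 are destroyed again and no bond to C12 is made or broken, so C12 keeps the configuration implied by the position of the enol double bond fixed in step 6. The step needs chemoselectivity for the enol ether over the (Z)-C14=C15 alkene, which the much higher nucleophilicity of the silyl enol ether towards the electrophilic carbene and a small excess of carbene source should secure, and it needs a single mode of ring opening, which is secured because only the bond opposite the CCl2 carbon can cleave and the product enone is too electron-poor to react again.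

Step 8
Reactants: 13 (4-carboxybutyl)triphenylphosphonium bromide; 14 (tert-butyldimethylsilyloxy)acetaldehyde
Product: 16 (Z)-7-(tert-butyldimethylsilyloxy)hept-5-enoic acid, via ylide sodium carboxylate 15 (not isolated)
Conditions: NaN(SiMe3)2 (2.1 equiv), THF, 0 °C; 14, −78 → 20 °C; then aq HCl to pH 4
Reagents that add atoms: none
Why: Wittig olefination with the non-stabilised ylide under lithium-free conditions is kinetically (Z)-selective and sets the later C5=C6 geometry.

Step 9
Reactants: 16 (Z)-7-(tert-butyldimethylsilyloxy)hept-5-enoic acid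
Product: 17 methyl (Z)-7-hydroxyhept-5-enoate
Conditions: HCl (0.2 M in MeOH), 20 °C
Reagents that add atoms: methanol, CO
Why: Acid-catalysed methanolysis achieves Fischer esterification and cleavage of the primary silyl ether in one operation without touching the (Z)-alkene.

Step 10
Reactants: 17 methyl (Z)-7-hydroxyhept-5-enoate
Product: 18 methyl (Z)-7-oxohept-5-enoate
Conditions: Dess–Martin periodinane, NaHCO3, CH2Cl2, 0 °C; used at once
Reagents that add atoms: none
Why: Buffered Dess–Martin oxidation should give the (Z)-enal without acid- or base-induced isomerisation to the (E)-enal.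

Step 11
Reactants: 12 (S)-2-chloro-4-[(Z)-oct-2-en-1-yl]-4-(triethylsilyloxy)cyclopent-2-en-1-one; 18 methyl (Z)-7-oxohept-5-enoate
Product: 20 methyl (5Z)-7-[(5S)-3-chloro-5-((Z)-oct-2-en-1-yl)-2-oxo-5-(triethylsilyloxy)cyclopent-3-en-1-yl]-7-hydroxyhept-5-enoate (diastereomer mixture at C7 and C8), via lithium dienolate 19 (not isolated)
Conditions: LiN(i-Pr)2, THF, −78 °C; 18, −78 °C; then AcOH, −78 °C
Reagents that add atoms: none
Why: Kinetic deprotonation at C8, the only enolisable position of the 4,4-disubstituted 2-chlorocyclopentenone, and aldol addition of the cross-conjugated lithium dienolate to the enal form the C7–C8 bond; the new stereocentres at C7 and C8 are removed in step 12, so the mixture is carried on.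

Step 12
Reactants: 20 methyl (5Z)-7-[(5S)-3-chloro-5-((Z)-oct-2-en-1-yl)-2-oxo-5-(triethylsilyloxy)cyclopent-3-en-1-yl]-7-hydroxyhept-5-enoate
Product: 22 methyl (5Z,7E)-7-[(2R)-4-chloro-2-((Z)-oct-2-en-1-yl)-5-oxo-2-(triethylsilyloxy)cyclopent-3-en-1-ylidene]hept-5-enoate, via C7 mesylate 21 (not isolated)
Conditions: MsCl, Et3N (excess), CH2Cl2, −20 → 20 °C
Reagents that add atoms: none
Why: Mesylation of the C7 alcohol and E1cB elimination through the C8 enolate should give the cross-conjugated dienone with the (7E) isomer (C6 anti to the C9 carbonyl) predominating and the (5Z) alkene untouched; any (7Z) isomer would be removed by chromatography.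

Step 13
Reactants: 22 methyl (5Z,7E)-7-[(2R)-4-chloro-2-((Z)-oct-2-en-1-yl)-5-oxo-2-(triethylsilyloxy)cyclopent-3-en-1-ylidene]hept-5-enoate
Product: 23 methyl (5Z,7E)-7-[(2R)-4-chloro-2-hydroxy-2-((Z)-oct-2-en-1-yl)-5-oxocyclopent-3-en-1-ylidene]hept-5-enoate
Conditions: HF·pyridine, pyridine, THF, 0 → 20 °C
Reagents that add atoms: none
Why: Buffered fluoride-mediated desilylation frees the tertiary alcohol without a base that could attack the dienone.

Step 14
Reactants: 23 methyl (5Z,7E)-7-[(2R)-4-chloro-2-hydroxy-2-((Z)-oct-2-en-1-yl)-5-oxocyclopent-3-en-1-ylidene]hept-5-enoate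
Product: 24 methyl (5Z,7E)-7-[(2R)-2-acetoxy-4-chloro-2-((Z)-oct-2-en-1-yl)-5-oxocyclopent-3-en-1-ylidene]hept-5-enoate
Conditions: Ac2O, DMAP, Et3N, CH2Cl2, 20 °C
Reagents that add atoms: acetic anhydride, CC(=O)OC(C)=O
Why: DMAP-catalysed acylation (nucleophilic catalysis) should acetylate the hindered tertiary allylic alcohol with retention at C12, since the C12–O bond is not broken.

**Compound list**

1 | (Z)-oct-2-en-1-ol | CCCCC/C=C\CO | starting material
2 | (Z)-1-chlorooct-2-ene | CCCCC/C=C\CCl | intermediate
3 | 3-(benzyloxy)cyclobutan-1-one | O=C1CC(OCc2ccccc2)C1 | starting material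
4 | (Z)-oct-2-enylbarium chloride | CCCCC/C=C\C[Ba]Cl | intermediate
5 | 3-(benzyloxy)-1-[(Z)-oct-2-en-1-yl]cyclobutan-1-ol (cis/trans mixture) | CCCCC/C=C\CC1(O)CC(OCc2ccccc2)C1 | intermediate
6 | {[3-(benzyloxy)-1-((Z)-oct-2-en-1-yl)cyclobutyl]oxy}triethylsilane | CCCCC/C=C\CC1(O[Si](CC)(CC)CC)CC(OCc2ccccc2)C1 | intermediate
7 | 3-[(Z)-oct-2-en-1-yl]-3-(triethylsilyloxy)cyclobutan-1-ol | CCCCC/C=C\CC1(O[Si](CC)(CC)CC)CC(O)C1 | intermediate
8 | 3-[(Z)-oct-2-en-1-yl]-3-(triethylsilyloxy)cyclobutan-1-one | CCCCC/C=C\CC1(O[Si](CC)(CC)CC)CC(=O)C1 | intermediate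
9 | lithium (S)-3-[(Z)-oct-2-en-1-yl]-3-(triethylsilyloxy)cyclobut-1-en-1-olate | CCCCC/C=C\C[C@@]1(O[Si](CC)(CC)CC)C=C(O[Li])C1 | intermediate
10 | (S)-1,3-bis(triethylsilyloxy)-3-[(Z)-oct-2-en-1-yl]cyclobut-1-ene | CCCCC/C=C\C[C@@]1(O[Si](CC)(CC)CC)C=C(O[Si](CC)(CC)CC)C1 | intermediate
11 | (3S)-5,5-dichloro-3-[(Z)-oct-2-en-1-yl]-1,3-bis(triethylsilyloxy)bicyclo[2.1.0]pentane (both ring-fusion diastereomers) | CCCCC/C=C\C[C@@]1(O[Si](CC)(CC)CC)C2C(Cl)(Cl)C2(O[Si](CC)(CC)CC)C1 | intermediate
12 | (S)-2-chloro-4-[(Z)-oct-2-en-1-yl]-4-(triethylsilyloxy)cyclopent-2-en-1-one | CCCCC/C=C\C[C@@]1(O[Si](CC)(CC)CC)C=C(Cl)C(=O)C1 | intermediate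
13 | (4-carboxybutyl)triphenylphosphonium bromide | OC(=O)CCCC[P+](c1ccccc1)(c1ccccc1)c1ccccc1.[Br-] | starting material
14 | (tert-butyldimethylsilyloxy)acetaldehyde | O=CCO[Si](C)(C)C(C)(C)C | starting material
15 | sodium 5-(triphenylphosphoranylidene)pentanoate | [Na+].[O-]C(=O)CCCC=P(c1ccccc1)(c1ccccc1)c1ccccc1 | intermediate
16 | (Z)-7-(tert-butyldimethylsilyloxy)hept-5-enoic acid | OC(=O)CCC/C=C\CO[Si](C)(C)C(C)(C)C | intermediate
17 | methyl (Z)-7-hydroxyhept-5-enoate | COC(=O)CCC/C=C\CO | intermediate
18 | methyl (Z)-7-oxohept-5-enoate | COC(=O)CCC/C=C\C=O | intermediate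
19 | lithium (S)-5-chloro-3-[(Z)-oct-2-en-1-yl]-3-(triethylsilyloxy)cyclopenta-1,4-dien-1-olate (cross-conjugated dienolate of 12) | CCCCC/C=C\C[C@@]1(O[Si](CC)(CC)CC)C=C(Cl)C(O[Li])=C1 | intermediate
20 | methyl (5Z)-7-[(5S)-3-chloro-5-((Z)-oct-2-en-1-yl)-2-oxo-5-(triethylsilyloxy)cyclopent-3-en-1-yl]-7-hydroxyhept-5-enoate (diastereomer mixture at C7 and C8) | CCCCC/C=C\C[C@@]1(O[Si](CC)(CC)CC)C=C(Cl)C(=O)C1C(O)/C=C\CCCC(=O)OC | intermediate
21 | methyl (5Z)-7-[(5S)-3-chloro-5-((Z)-oct-2-en-1-yl)-2-oxo-5-(triethylsilyloxy)cyclopent-3-en-1-yl]-7-(methylsulfonyloxy)hept-5-enoate (diastereomer mixture) | CCCCC/C=C\C[C@@]1(O[Si](CC)(CC)CC)C=C(Cl)C(=O)C1C(OS(C)(=O)=O)/C=C\CCCC(=O)OC | intermediate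
22 | methyl (5Z,7E)-7-[(2R)-4-chloro-2-((Z)-oct-2-en-1-yl)-5-oxo-2-(triethylsilyloxy)cyclopent-3-en-1-ylidene]hept-5-enoate | CCCCC/C=C\C[C@@]1(O[Si](CC)(CC)CC)C=C(Cl)C(=O)/C1=C/C=C\CCCC(=O)OC | intermediate
23 | methyl (5Z,7E)-7-[(2R)-4-chloro-2-hydroxy-2-((Z)-oct-2-en-1-yl)-5-oxocyclopent-3-en-1-ylidene]hept-5-enoate | CCCCC/C=C\C[C@@]1(O)C=C(Cl)C(=O)/C1=C/C=C\CCCC(=O)OC | intermediate
24 | methyl (5Z,7E)-7-[(2R)-2-acetoxy-4-chloro-2-((Z)-oct-2-en-1-yl)-5-oxocyclopent-3-en-1-ylidene]hept-5-enoate | CCCCC/C=C\C[C@@]1(OC(C)=O)C=C(Cl)C(=O)/C1=C/C=C\CCCC(=O)OC | target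

**Step count**

Total step count: 14. Longest linear sequence: 11 steps (steps 1–7 and 11–14); steps 8–10 make the side-chain aldehyde.

**Steps most likely to fail**

Step 7 (ring expansion). The carbene may also attack the C14=C15 alkene, the base may cleave the enol silane back to the ketone (which would erase the desymmetrisation), or the 3-silyloxycyclobutene may undergo thermal electrocyclic opening before cyclopropanation. The fallback still enlarges the four-membered ring to the five-membered one, but by a carbenoid route on the ketone, and sets out from 8. Addition of dichloromethyllithium (CH2Cl2, LiN(i-Pr)2, THF, −100 °C) would give 1-(dichloromethyl)-3-[(Z)-oct-2-en-1-yl]-3-(triethylsilyloxy)cyclobutan-1-ol F1 as the adduct. Treatment with LiN(i-Pr)2 (2 equiv, THF, −78 → 0 °C) should trigger the β-oxido carbenoid ring enlargement with loss of LiCl to lithium 2-chloro-4-[(Z)-oct-2-en-1-yl]-4-(triethylsilyloxy)cyclopent-1-en-1-olate F2 in the flask, where either ring carbon may migrate because the two are enantiotopic. Trapping with PhSeCl at −78 °C should give 2-chloro-4-[(Z)-oct-2-en-1-yl]-2-(phenylselanyl)-4-(triethylsilyloxy)cyclopentan-1-one F3 after work-up. Oxidation (H2O2, pyridine, CH2Cl2, 0 °C) should give 2-chloro-4-[(Z)-oct-2-en-1-yl]-2-(phenylseleninyl)-4-(triethylsilyloxy)cyclopentan-1-one F4 in the flask. Syn-elimination of this selenoxide toward C11 should give racemic 2-chloro-4-[(Z)-oct-2-en-1-yl]-4-(triethylsilyloxy)cyclopent-2-en-1-one F5 as the product. Because this sequence passes through the achiral ketone without desymmetrisation, the enantiomers of F5 would be separated by preparative chromatography on a chiral stationary phase; the (S)-enantiomer is 12, where the route is rejoined.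

Step 6 (desymmetrisation). The silyloxy and octenyl groups on C12 may differ too little to bias the ring pucker, so that the chiral amide discriminates poorly between the two enantiotopic α-methylene groups and the enantiomeric purity stays low. The fallback gives up asymmetric induction for resolution and sets out from 8. Deprotonation with achiral LiN(i-Pr)2 in the presence of Et3SiCl (THF, −78 °C) would pass through racemic lithium 3-[(Z)-oct-2-en-1-yl]-3-(triethylsilyloxy)cyclobut-1-en-1-olate F6 in the flask. Its silylation there would give racemic 1,3-bis(triethylsilyloxy)-3-[(Z)-oct-2-en-1-yl]cyclobut-1-ene F7 as the enol silane. Under the conditions of step 7 this should give racemic 5,5-dichloro-3-[(Z)-oct-2-en-1-yl]-1,3-bis(triethylsilyloxy)bicyclo[2.1.0]pentane F8 in the flask. Its opening with loss of Et3SiCl should give racemic 2-chloro-4-[(Z)-oct-2-en-1-yl]-4-(triethylsilyloxy)cyclopent-2-en-1-one F5 once more. The enantiomers would be separated by preparative chromatography on a chiral stationary phase, and the (S)-enantiomer is 12, where the route is rejoined.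

Step 2 (allylbarium addition). If temperature control is lost, the allylmetal may react through its γ-carbon (allylic transposition to the branched carbinol) or equilibrate from (Z) to (E). The fallback builds the side chain through an alkyne and sets out from 3. Barbier propargylation (propargyl bromide, Zn dust, THF/aq NH4Cl) would give 3-(benzyloxy)-1-(prop-2-yn-1-yl)cyclobutan-1-ol F9 as the carbinol. Silylation (Et3SiOTf, 2,6-lutidine) would give {[3-(benzyloxy)-1-(prop-2-yn-1-yl)cyclobutyl]oxy}triethylsilane F10 as the silyl ether. Deprotonation with n-BuLi (THF, −78 °C) would give {3-[3-(benzyloxy)-1-(triethylsilyloxy)cyclobutyl]prop-1-yn-1-yl}lithium F11 in the flask. Alkylation with 1-iodopentane (DMPU, −78 → 20 °C) would give {[3-(benzyloxy)-1-(oct-2-yn-1-yl)cyclobutyl]oxy}triethylsilane F12 as the internal alkyne. Semihydrogenation (H2, Lindlar catalyst: Pd on CaCO3 poisoned with Pb(OAc)2, quinoline) would set the (Z)-alkene and give 6, where the route is rejoined.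

**Further compounds**

F1 | step 7 | 1-(dichloromethyl)-3-[(Z)-oct-2-en-1-yl]-3-(triethylsilyloxy)cyclobutan-1-ol | CCCCC/C=C\CC1(O[Si](CC)(CC)CC)CC(O)(C(Cl)Cl)C1
F2 | step 7 | lithium 2-chloro-4-[(Z)-oct-2-en-1-yl]-4-(triethylsilyloxy)cyclopent-1-en-1-olate (racemic) | CCCCC/C=C\CC1(O[Si](CC)(CC)CC)CC(Cl)=C(O[Li])C1
F3 | step 7 | 2-chloro-4-[(Z)-oct-2-en-1-yl]-2-(phenylselanyl)-4-(triethylsilyloxy)cyclopentan-1-one (racemic, both diastereomers) | CCCCC/C=C\CC1(O[Si](CC)(CC)CC)CC(Cl)([Se]c2ccccc2)C(=O)C1
F4 | step 7 | 2-chloro-4-[(Z)-oct-2-en-1-yl]-2-(phenylseleninyl)-4-(triethylsilyloxy)cyclopentan-1-one (racemic, diastereomer mixture) | CCCCC/C=C\CC1(O[Si](CC)(CC)CC)CC(Cl)([Se](=O)c2ccccc2)C(=O)C1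
F5 | step 7 | racemic 2-chloro-4-[(Z)-oct-2-en-1-yl]-4-(triethylsilyloxy)cyclopent-2-en-1-one | CCCCC/C=C\CC1(O[Si](CC)(CC)CC)C=C(Cl)C(=O)C1
F6 | step 6 | racemic lithium 3-[(Z)-oct-2-en-1-yl]-3-(triethylsilyloxy)cyclobut-1-en-1-olate | CCCCC/C=C\CC1(O[Si](CC)(CC)CC)C=C(O[Li])C1
F7 | step 6 | racemic 1,3-bis(triethylsilyloxy)-3-[(Z)-oct-2-en-1-yl]cyclobut-1-ene | CCCCC/C=C\CC1(O[Si](CC)(CC)CC)C=C(O[Si](CC)(CC)CC)C1
F8 | step 6 | racemic 5,5-dichloro-3-[(Z)-oct-2-en-1-yl]-1,3-bis(triethylsilyloxy)bicyclo[2.1.0]pentane (diastereomer mixture) | CCCCC/C=C\CC1(O[Si](CC)(CC)CC)C2C(Cl)(Cl)C2(O[Si](CC)(CC)CC)C1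
F9 | step 2 | 3-(benzyloxy)-1-(prop-2-yn-1-yl)cyclobutan-1-ol | C#CCC1(O)CC(OCc2ccccc2)C1
F10 | step 2 | {[3-(benzyloxy)-1-(prop-2-yn-1-yl)cyclobutyl]oxy}triethylsilane | C#CCC1(O[Si](CC)(CC)CC)CC(OCc2ccccc2)C1
F11 | step 2 | {3-[3-(benzyloxy)-1-(triethylsilyloxy)cyclobutyl]prop-1-yn-1-yl}lithium | [Li]C#CCC1(O[Si](CC)(CC)CC)CC(OCc2ccccc2)C1
F12 | step 2 | {[3-(benzyloxy)-1-(oct-2-yn-1-yl)cyclobutyl]oxy}triethylsilane | CCCCCC#CCC1(O[Si](CC)(CC)CC)CC(OCc2ccccc2)C1
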